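**Strategy.** Ring A of the flavanone is built de novo around the C6 ether oxygen, so the doubly flanked diaryl ether is never made by aryl C–O coupling. A racemic 4-aryloxy-3-benzyloxycyclobutenone, assembled from an aryloxyketene and benzyl ethynyl ether, is heated with (triisopropylsilyloxy)acetylene; one operation forms the C7–C8 and C4a–C8a bonds and closes the benzene ring with oxygen on C5, C6, C7 and C8a. The step exploits the ring A pattern in which O1 (on C8a) is meta to the C7 and C5 oxygens and para to the C6 aryloxy group; O1 emerges as the only silyl ether. The flavone and the (2S)-flavanone ring C are then grown on this core.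

Key step: step 6

Remark: (triisopropylsilyloxy)acetylene is treated as a non-catalogue reagent and is therefore prepared within the route (step 5); 1, 2, 5, 6, 12, 21 and 26 are catalogue chemicals.

**Route**

Step 1
Reactants: 1 methyl 4-hydroxybenzoate; 2 bromoacetic acid
Product: 3 [4-(methoxycarbonyl)phenoxy]acetic acid
Conditions: NaH (2.2 equiv), THF/DMF, 0 °C → 50 °C; then 1 M HCl
Reagents that add atoms: none
Why: Williamson etherification, in which the sodium phenoxide displaces bromide from sodium bromoacetate by SN2, and the absence of hydroxide leaves the methyl ester intact.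

Step 2
Reactants: 3 [4-(methoxycarbonyl)phenoxy]acetic acid
Product: 4 [4-(methoxycarbonyl)phenoxy]acetyl chloride
Conditions: (COCl)2, DMF (cat.), CH2Cl2, 0 °C → rt
Reagents that add atoms: oxalyl chloride, ClC(=O)C(Cl)=O
Why: Acid chloride formation through the catalytic chloroiminium species is mild enough for the methyl ester and the aryl ether.

Step 3
Reactants: 5 benzyl alcohol; 6 trichloroethylene
Product: 9 benzyl ethynyl ether, via (E)-benzyl 1,2-dichlorovinyl ether 7 (not isolated), via lithium (benzyloxy)ethynide 8 (not isolated)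
Conditions: KH (1.1 equiv), THF, 0 °C; 6, −50 °C → rt; n-BuLi (2.4 equiv), −78 → −40 °C; aq. NH4Cl, −78 °C; used at once as a cold solution
Reagents that add atoms: none
Why: Alkynyl ether synthesis from trichloroethylene, in which alkoxide addition–elimination gives the dichlorovinyl ether and n-BuLi then effects dehydrochlorination and chlorine–lithium exchange to the alkoxyacetylide, which is protonated cold because benzyl alkynyl ethers rearrange on warming.

Step 4
Reactants: 4 [4-(methoxycarbonyl)phenoxy]acetyl chloride; 9 benzyl ethynyl ether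
Product: 11 racemic methyl 4-{[2-(benzyloxy)-4-oxocyclobut-2-en-1-yl]oxy}benzoate, via aryloxyketene 10 (not isolated)
Conditions: Et3N (1.3 equiv), 9 (1.5 equiv), CH2Cl2, 0 °C → rt, slow addition of 4
Reagents that add atoms: none
Why: Ketene–ynol ether [2+2] cycloaddition, in which the ketene carbonyl carbon bonds to the nucleophilic terminal carbon of 9, so that benzyloxy ends on C3 and aryloxy on the sp3 carbon C4 (a racemic centre that is erased later).

Step 5
Reactants: 12 ethyl formate
Product: 14 (triisopropylsilyloxy)acetylene, via lithium ethynolate 13 (not isolated)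
Conditions: CH2Br2, lithium 2,2,6,6-tetramethylpiperidide, THF, −78 °C; n-BuLi, −78 °C → rt; i-Pr3SiCl, −78 °C → rt
Reagents that add atoms: dibromomethane, BrCBr; triisopropylsilyl chloride, CC(C)[Si](Cl)(C(C)C)C(C)C
Why: Kowalski ester-to-ynolate homologation, in which dibromomethyllithium adds to the formate, bromine–lithium exchange and 1,2-hydrogen shift of the bromo enolate give the ynolate, and the bulky silyl chloride is expected to silylate at oxygen.

Step 6
Reactants: 11 racemic methyl 4-{[2-(benzyloxy)-4-oxocyclobut-2-en-1-yl]oxy}benzoate; 14 (triisopropylsilyloxy)acetylene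
Product: 19 methyl 4-[2-(benzyloxy)-6-hydroxy-4-(triisopropylsilyloxy)phenoxy]benzoate, via vinylketene 15 (not isolated), via vinylcyclobutenone 16 (not isolated), via dienylketene 17 (not isolated), via cyclohexadienone 18 (not isolated)
Conditions: 14 (2 equiv), toluene (dilute), 80 °C then 110 °C, slow addition of 11
Reagents that add atoms: none
Why: This is a Danheiser benzannulation in its siloxyalkyne form, the closest known reaction type being the thermal union of cyclobutenones with (trialkylsilyloxy)alkynes to give resorcinol monosilyl ethers. Heating opens 11 by 4π electrocyclic cleavage of the C1–C4 bond to vinylketene 15, which takes up 14 in a [2+2] cycloaddition to give 4-vinylcyclobutenone 16, and a second 4π opening gives dienylketene 17. The six-membered ring closes by thermal disrotatory 6π electrocyclisation, the ketene carbon bonding to the aryloxy-bearing terminus, and cyclohexadienone 18 tautomerises to the phenol. No stereocentre is created, and the racemic centre of 11 is erased on aromatisation. The selectivity needed is silyloxy para to aryloxy; it is secured because the electrophilic ketene carbonyl carbon bonds to the unsubstituted nucleophilic carbon of 14, and because the aryloxy donor rotates outward in the first opening, leaving only hydrogen inside at the closing terminus. Excess 14 and slow addition of 11 should keep ketene intermediates from acylating the product phenol.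

Step 7
Reactants: 19 methyl 4-[2-(benzyloxy)-6-hydroxy-4-(triisopropylsilyloxy)phenoxy]benzoate
Product: 20 methyl 4-[2,6-bis(benzyloxy)-4-(triisopropylsilyloxy)phenoxy]benzoate
Conditions: BnBr, K2CO3, acetone, 50 °C
Reagents that add atoms: benzyl bromide, BrCc1ccccc1
Why: Williamson O-benzylation under mild carbonate conditions spares the aryl silyl ether and the methyl ester and makes ring A symmetric about the C6–C8a axis, so the later ring closure has no regiochemical choice.

Step 8
Reactants: 21 2',4',6'-trihydroxyacetophenone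
Product: 22 1-[2,4-bis(benzyloxy)-6-hydroxyphenyl]ethan-1-one
Conditions: BnBr (2.1 equiv), K2CO3, acetone, reflux
Reagents that add atoms: benzyl bromide, BrCc1ccccc1
Why: Williamson benzylation stops at the dibenzyl ether because the remaining ortho hydroxyl is deactivated by its hydrogen bond to the ketone.

Step 9
Reactants: 20 methyl 4-[2,6-bis(benzyloxy)-4-(triisopropylsilyloxy)phenoxy]benzoate; 22 1-[2,4-bis(benzyloxy)-6-hydroxyphenyl]ethan-1-one
Product: 23 1-[2,4-bis(benzyloxy)-6-hydroxyphenyl]-3-{4-[2,6-bis(benzyloxy)-4-(triisopropylsilyloxy)phenoxy]phenyl}propane-1,3-dione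
Conditions: 22, LiN(SiMe3)2 (4 equiv), THF, −78 °C; then 20, −78 → 50 °C; 1 M HCl
Reagents that add atoms: none
Why: Crossed Claisen condensation (the ester variant of the Baker–Venkataraman diketone synthesis) of the ketone dianion with the methyl benzoate, which needs no saponification and uses a non-nucleophilic base, so the aryl silyl ether survives.

Step 10
Reactants: 23 the 1,3-diketone
Product: 24 5,7-bis(benzyloxy)-2-{4-[2,6-bis(benzyloxy)-4-(triisopropylsilyloxy)phenoxy]phenyl}-4H-chromen-4-one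
Conditions: H2SO4 (cat.), AcOH, 60 °C
Reagents that add atoms: none
Why: Acid-catalysed cyclodehydration of the 1-(2-hydroxyaryl)-1,3-diketone (final stage of the Baker–Venkataraman flavone synthesis), the phenol adding to the enolised distal carbonyl with loss of water.

Step 11
Reactants: 24 the silyl-protected flavone
Product: 25 5,7-bis(benzyloxy)-2-{4-[2,6-bis(benzyloxy)-4-hydroxyphenoxy]phenyl}-4H-chromen-4-one
Conditions: Bu4NF, AcOH, THF, 0 °C
Reagents that add atoms: none
Why: Fluoride cleavage of the aryl silyl ether, buffered with acetic acid, frees O1 alone because every other oxygen is a benzyl ether.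

Step 12
Reactants: 26 1-[4-(benzyloxy)phenyl]ethan-1-one
Product: 27 methyl 3-[4-(benzyloxy)phenyl]-3-oxopropanoate
Conditions: NaH, (MeO)2CO, THF, reflux; AcOH quench
Reagents that add atoms: dimethyl carbonate, COC(=O)OC
Why: Crossed Claisen C-acylation of the ketone enolate with dimethyl carbonate is driven by formation of the stabilised β-keto ester enolate.

Step 13
Reactants: 27 methyl 3-[4-(benzyloxy)phenyl]-3-oxopropanoate
Product: 28 methyl (3R)-3-[4-(benzyloxy)phenyl]-3-hydroxypropanoate
Conditions: RuCl[(R,R)-TsDPEN](p-cymene) (1 mol %), HCO2H/Et3N, DMF, 40 °C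
Reagents that add atoms: none
Why: Noyori asymmetric transfer hydrogenation of the aryl ketone, in which the (R,R)-ligand should deliver hydride to the face that gives the (R)-benzylic alcohol, as with acetophenone-type substrates, while benzyl ethers are inert.

Step 14
Reactants: 25 the flavone phenol; 28 methyl (3R)-3-[4-(benzyloxy)phenyl]-3-hydroxypropanoate
Product: 29 methyl (3S)-3-[4-(benzyloxy)phenyl]-3-(3,5-bis(benzyloxy)-4-{4-[5,7-bis(benzyloxy)-4-oxo-4H-chromen-2-yl]phenoxy}phenoxy)propanoate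
Conditions: PPh3, DIAD, toluene, 0 °C → rt
Reagents that add atoms: none
Why: Mitsunobu etherification, in which the O1 phenol displaces the oxyphosphonium group by SN2 with inversion, turning the (R)-alcohol into the (S)-aryl ether that becomes C2, with nonpolar solvent and low temperature chosen to disfavour ionisation and elimination.

Step 15
Reactants: 29 the (3S)-aryloxy ester
Product: 30 (3S)-3-[4-(benzyloxy)phenyl]-3-(3,5-bis(benzyloxy)-4-{4-[5,7-bis(benzyloxy)-4-oxo-4H-chromen-2-yl]phenoxy}phenoxy)propanoic acid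
Conditions: LiOH, THF/MeOH/H2O, 0 °C; then 1 M HCl
Reagents that add atoms: lithium hydroxide, [Li+].[OH-]
Why: Saponification of the methyl ester at low temperature, where acyl substitution should outrun β-elimination of the aryloxide and the stereocentre carries no acidic hydrogen.

Step 16
Reactants: 30 the (3S)-aryloxy acid
Product: 32 (2S)-5,7-bis(benzyloxy)-2-[4-(benzyloxy)phenyl]-6-{4-[5,7-bis(benzyloxy)-4-oxo-4H-chromen-2-yl]phenoxy}-2,3-dihydro-4H-chromen-4-one, via mixed anhydride 31 (not isolated)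
Conditions: (CF3CO)2O, CH2Cl2, 0 °C → rt
Reagents that add atoms: none
Why: Intramolecular Friedel–Crafts acylation through the mixed trifluoroacetic anhydride onto the phloroglucinol-type ring A forms C4–C4a, the two positions ortho to O1 being equivalent by symmetry and the C2 centre not taking part.

Step 17
Reactants: 32 the pentabenzyl flavanone–flavone
Product: 33 (2S)-5,7-dihydroxy-6-[4-(5,7-dihydroxy-4-oxo-4H-chromen-2-yl)phenoxy]-2-(4-hydroxyphenyl)-2,3-dihydro-4H-chromen-4-one
Conditions: H2 (1 atm), 10% Pd/C, EtOAc/MeOH, rt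
Reagents that add atoms: none
Why: Catalytic hydrogenolysis removes the five benzyl ethers under neutral conditions that should leave the flavone C2=C3 bond, both ketones and the (2S) centre untouched if stopped at complete debenzylation.

**Compound list**

1 | methyl 4-hydroxybenzoate | COC(=O)c1ccc(O)cc1 | starting material
2 | bromoacetic acid | OC(=O)CBr | starting material
3 | [4-(methoxycarbonyl)phenoxy]acetic acid | COC(=O)c1ccc(OCC(=O)O)cc1 | intermediate
4 | [4-(methoxycarbonyl)phenoxy]acetyl chloride | COC(=O)c1ccc(OCC(=O)Cl)cc1 | intermediate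
5 | benzyl alcohol | OCc1ccccc1 | starting material
6 | trichloroethylene | ClC=C(Cl)Cl | starting material
7 | (E)-benzyl 1,2-dichlorovinyl ether | Cl/C=C(/Cl)OCc1ccccc1 | intermediate (not isolated)
8 | lithium (benzyloxy)ethynide | [Li]C#COCc1ccccc1 | intermediate (not isolated)
9 | benzyl ethynyl ether | C#COCc1ccccc1 | intermediate
10 | methyl 4-[(2-oxoethenyl)oxy]benzoate (aryloxyketene) | COC(=O)c1ccc(OC=C=O)cc1 | intermediate (not isolated)
11 | racemic methyl 4-{[2-(benzyloxy)-4-oxocyclobut-2-en-1-yl]oxy}benzoate | O=C1C=C(OCc2ccccc2)C1Oc1ccc(C(=O)OC)cc1 | intermediate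
12 | ethyl formate | CCOC=O | starting material
13 | lithium ethynolate | [Li+].[O-]C#C | intermediate (not isolated)
14 | (triisopropylsilyloxy)acetylene | C#CO[Si](C(C)C)(C(C)C)C(C)C | intermediate
15 | methyl 4-{[(1Z)-2-(benzyloxy)-4-oxobuta-1,3-dien-1-yl]oxy}benzoate (vinylketene, aryloxy trans to the ketene carbon) | O=C=C/C(OCc1ccccc1)=C/Oc1ccc(cc1)C(=O)OC | intermediate (not isolated)
16 | racemic methyl 4-({(1Z)-2-(benzyloxy)-2-[4-oxo-2-(triisopropylsilyloxy)cyclobut-2-en-1-yl]ethenyl}oxy)benzoate | O=C1C=C(O[Si](C(C)C)(C(C)C)C(C)C)C1/C(OCc1ccccc1)=C/Oc1ccc(cc1)C(=O)OC | intermediate (not isolated)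
17 | methyl 4-{[(1Z,3E)-2-(benzyloxy)-6-oxo-4-(triisopropylsilyloxy)hexa-1,3,5-trien-1-yl]oxy}benzoate (dienylketene) | O=C=C/C(O[Si](C(C)C)(C(C)C)C(C)C)=C\C(OCc1ccccc1)=C\Oc1ccc(cc1)C(=O)OC | intermediate (not isolated)
18 | racemic methyl 4-{[2-(benzyloxy)-6-oxo-4-(triisopropylsilyloxy)cyclohexa-2,4-dien-1-yl]oxy}benzoate | O=C1C=C(O[Si](C(C)C)(C(C)C)C(C)C)C=C(OCc2ccccc2)C1Oc1ccc(cc1)C(=O)OC | intermediate (not isolated)
19 | methyl 4-[2-(benzyloxy)-6-hydroxy-4-(triisopropylsilyloxy)phenoxy]benzoate | COC(=O)c1ccc(Oc2c(O)cc(O[Si](C(C)C)(C(C)C)C(C)C)cc2OCc2ccccc2)cc1 | intermediate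
20 | methyl 4-[2,6-bis(benzyloxy)-4-(triisopropylsilyloxy)phenoxy]benzoate | COC(=O)c1ccc(Oc2c(OCc3ccccc3)cc(O[Si](C(C)C)(C(C)C)C(C)C)cc2OCc2ccccc2)cc1 | intermediate
21 | 2',4',6'-trihydroxyacetophenone | CC(=O)c1c(O)cc(O)cc1O | starting material
22 | 1-[2,4-bis(benzyloxy)-6-hydroxyphenyl]ethan-1-one | CC(=O)c1c(O)cc(OCc2ccccc2)cc1OCc1ccccc1 | intermediate
23 | 1-[2,4-bis(benzyloxy)-6-hydroxyphenyl]-3-{4-[2,6-bis(benzyloxy)-4-(triisopropylsilyloxy)phenoxy]phenyl}propane-1,3-dione | O=C(CC(=O)c1ccc(Oc2c(OCc3ccccc3)cc(O[Si](C(C)C)(C(C)C)C(C)C)cc2OCc2ccccc2)cc1)c1c(O)cc(OCc2ccccc2)cc1OCc1ccccc1 | intermediate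
24 | 5,7-bis(benzyloxy)-2-{4-[2,6-bis(benzyloxy)-4-(triisopropylsilyloxy)phenoxy]phenyl}-4H-chromen-4-one | O=c1cc(-c2ccc(Oc3c(OCc4ccccc4)cc(O[Si](C(C)C)(C(C)C)C(C)C)cc3OCc3ccccc3)cc2)oc2cc(OCc3ccccc3)cc(OCc3ccccc3)c12 | intermediate
25 | 5,7-bis(benzyloxy)-2-{4-[2,6-bis(benzyloxy)-4-hydroxyphenoxy]phenyl}-4H-chromen-4-one | O=c1cc(-c2ccc(Oc3c(OCc4ccccc4)cc(O)cc3OCc3ccccc3)cc2)oc2cc(OCc3ccccc3)cc(OCc3ccccc3)c12 | intermediate
26 | 1-[4-(benzyloxy)phenyl]ethan-1-one | CC(=O)c1ccc(OCc2ccccc2)cc1 | starting material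
27 | methyl 3-[4-(benzyloxy)phenyl]-3-oxopropanoate | COC(=O)CC(=O)c1ccc(OCc2ccccc2)cc1 | intermediate
28 | methyl (3R)-3-[4-(benzyloxy)phenyl]-3-hydroxypropanoate | COC(=O)C[C@@H](O)c1ccc(OCc2ccccc2)cc1 | intermediate
29 | methyl (3S)-3-[4-(benzyloxy)phenyl]-3-(3,5-bis(benzyloxy)-4-{4-[5,7-bis(benzyloxy)-4-oxo-4H-chromen-2-yl]phenoxy}phenoxy)propanoate | COC(=O)C[C@H](Oc1cc(OCc2ccccc2)c(Oc2ccc(-c3cc(=O)c4c(OCc5ccccc5)cc(OCc5ccccc5)cc4o3)cc2)c(OCc2ccccc2)c1)c1ccc(OCc2ccccc2)cc1 | intermediate
30 | (3S)-3-[4-(benzyloxy)phenyl]-3-(3,5-bis(benzyloxy)-4-{4-[5,7-bis(benzyloxy)-4-oxo-4H-chromen-2-yl]phenoxy}phenoxy)propanoic acid | OC(=O)C[C@H](Oc1cc(OCc2ccccc2)c(Oc2ccc(-c3cc(=O)c4c(OCc5ccccc5)cc(OCc5ccccc5)cc4o3)cc2)c(OCc2ccccc2)c1)c1ccc(OCc2ccccc2)cc1 | intermediate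
31 | mixed anhydride of acid 30 with trifluoroacetic acid, (3S) | O=C(C[C@H](Oc1cc(OCc2ccccc2)c(Oc2ccc(-c3cc(=O)c4c(OCc5ccccc5)cc(OCc5ccccc5)cc4o3)cc2)c(OCc2ccccc2)c1)c1ccc(OCc2ccccc2)cc1)OC(=O)C(F)(F)F | intermediate (not isolated)
32 | (2S)-5,7-bis(benzyloxy)-2-[4-(benzyloxy)phenyl]-6-{4-[5,7-bis(benzyloxy)-4-oxo-4H-chromen-2-yl]phenoxy}-2,3-dihydro-4H-chromen-4-one | O=C1C[C@@H](c2ccc(OCc3ccccc3)cc2)Oc2cc(OCc3ccccc3)c(Oc3ccc(-c4cc(=O)c5c(OCc6ccccc6)cc(OCc6ccccc6)cc5o4)cc3)c(OCc3ccccc3)c21 | intermediate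
33 | (2S)-5,7-dihydroxy-6-[4-(5,7-dihydroxy-4-oxo-4H-chromen-2-yl)phenoxy]-2-(4-hydroxyphenyl)-2,3-dihydro-4H-chromen-4-one | O=C1C[C@@H](c2ccc(O)cc2)Oc2cc(O)c(Oc3ccc(-c4cc(=O)c5c(O)cc(O)cc5o4)cc3)c(O)c21 | target

**Step count and risk**

Total: 17 steps. Longest linear sequence: 12 steps (steps 1, 2, 4, 6, 7, 9, 10, 11, 14, 15, 16, 17).

Steps most likely to fail:

1. Step 6 (benzannulation). The 3-benzyloxy group stabilises the cyclobutenone as a vinylogous ester, so ring opening may need temperatures at which the terminal siloxyalkyne isomerises to the silylketene. Ketene intermediates may also oligomerise or O-acylate the product phenol. The fallback replaces ring construction by copper-mediated C–O coupling; it sets out from 21 and comes back to the route at 20.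
 - Silylation of the unchelated 4'-hydroxyl (i-Pr3SiCl, imidazole, DMF, 0 °C) should give 1-[2,6-dihydroxy-4-(triisopropylsilyloxy)phenyl]ethan-1-one F1.
 - Double Mitsunobu benzylation (BnOH, PPh3, DIAD, THF) should give 1-[2,6-bis(benzyloxy)-4-(triisopropylsilyloxy)phenyl]ethan-1-one F2.
 - Baeyer–Villiger oxidation (mCPBA, NaHCO3, CH2Cl2) should give 2,6-bis(benzyloxy)-4-(triisopropylsilyloxy)phenyl acetate F3.
 - Ammonolysis (NH3, MeOH, 0 °C) should give 2,6-bis(benzyloxy)-4-(triisopropylsilyloxy)phenol F4.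
 - Chan–Lam coupling of F4 with [4-(methoxycarbonyl)phenyl]boronic acid (Cu(OAc)2, pyridine, 4 Å sieves, CH2Cl2, air, rt) should give 20.

2. Step 5 (siloxyalkyne). The formate adduct may collapse early and take up a second carbenoid. The unhindered ynolate may also be silylated at carbon, leading to the silylketene. The fallback forms the O–C bond before the alkyne; it sets out from 6 and comes back at 14.
 - Potassium triisopropylsilanolate (i-Pr3SiOH, KH, THF) is added to 6 by addition–elimination to give (E)-1,2-dichlorovinyl triisopropylsilyl ether F5.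
 - Treatment with n-BuLi (2.2 equiv, THF, −78 °C) and cold aqueous NH4Cl should give 14.

3. Step 14 (Mitsunobu). Ionisation of the oxyphosphonium intermediate at the 4-benzyloxybenzylic carbon would erode enantiomeric purity. Deprotonation next to the ester would lead to elimination to the cinnamate. The fallback sets C2 by asymmetric conjugate arylation instead of substitution; it sets out from 25 and comes back at 32.
 - Vilsmeier–Haack-type acetylation ortho to the free hydroxyl (N,N-dimethylacetamide, POCl3; aqueous NaOAc) should give 5,7-bis(benzyloxy)-2-{4-[3-acetyl-2,6-bis(benzyloxy)-4-hydroxyphenoxy]phenyl}-4H-chromen-4-one F6.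
 - Condensation with Me2NCH(OMe)2 (toluene, 90 °C) should give the enaminone 5,7-bis(benzyloxy)-2-(4-{2,6-bis(benzyloxy)-3-[(2E)-3-(dimethylamino)prop-2-enoyl]-4-hydroxyphenoxy}phenyl)-4H-chromen-4-one F7.
 - Acid-induced ring closure (HCl, CH2Cl2, rt) should give 5,7-bis(benzyloxy)-6-{4-[5,7-bis(benzyloxy)-4-oxo-4H-chromen-2-yl]phenoxy}-4H-chromen-4-one F8.
 - Enantioselective conjugate addition of 4-(benzyloxy)phenylboronic acid to the unsubstituted chromone of F8 should give 32. Conditions: Pd(OCOCF3)2, the t-BuPyOX enantiomer that leads to the 2S series, NH4PF6, H2O, ClCH2CH2Cl, 60 °C. The 2-aryl chromone is expected to stay inert.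

**Further compounds**

F1 | step 6 | 1-[2,6-dihydroxy-4-(triisopropylsilyloxy)phenyl]ethan-1-one | CC(=O)c1c(O)cc(O[Si](C(C)C)(C(C)C)C(C)C)cc1O
F2 | step 6 | 1-[2,6-bis(benzyloxy)-4-(triisopropylsilyloxy)phenyl]ethan-1-one | CC(=O)c1c(OCc2ccccc2)cc(O[Si](C(C)C)(C(C)C)C(C)C)cc1OCc1ccccc1
F3 | step 6 | 2,6-bis(benzyloxy)-4-(triisopropylsilyloxy)phenyl acetate | CC(=O)Oc1c(OCc2ccccc2)cc(O[Si](C(C)C)(C(C)C)C(C)C)cc1OCc1ccccc1
F4 | step 6 | 2,6-bis(benzyloxy)-4-(triisopropylsilyloxy)phenol | Oc1c(OCc2ccccc2)cc(O[Si](C(C)C)(C(C)C)C(C)C)cc1OCc1ccccc1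
F5 | step 5 | (E)-1,2-dichlorovinyl triisopropylsilyl ether | Cl/C=C(/Cl)O[Si](C(C)C)(C(C)C)C(C)C
F6 | step 14 | 5,7-bis(benzyloxy)-2-{4-[3-acetyl-2,6-bis(benzyloxy)-4-hydroxyphenoxy]phenyl}-4H-chromen-4-one | CC(=O)c1c(O)cc(OCc2ccccc2)c(Oc2ccc(-c3cc(=O)c4c(OCc5ccccc5)cc(OCc5ccccc5)cc4o3)cc2)c1OCc1ccccc1
F7 | step 14 | 5,7-bis(benzyloxy)-2-(4-{2,6-bis(benzyloxy)-3-[(2E)-3-(dimethylamino)prop-2-enoyl]-4-hydroxyphenoxy}phenyl)-4H-chromen-4-one | CN(C)/C=C/C(=O)c1c(O)cc(OCc2ccccc2)c(Oc2ccc(-c3cc(=O)c4c(OCc5ccccc5)cc(OCc5ccccc5)cc4o3)cc2)c1OCc1ccccc1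
F8 | step 14 | 5,7-bis(benzyloxy)-6-{4-[5,7-bis(benzyloxy)-4-oxo-4H-chromen-2-yl]phenoxy}-4H-chromen-4-one | O=c1ccoc2cc(OCc3ccccc3)c(Oc3ccc(-c4cc(=O)c5c(OCc6ccccc6)cc(OCc6ccccc6)cc5o4)cc3)c(OCc3ccccc3)c12
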